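**Plan**

- Retrosynthetic cuts, in order: C12=C13 (Wittig with a succinimide ylide); the C7–O bond and C8=C17 (allylic oxidation, methylenation of an 8-ketone); C9–C11 (cross-coupling at a C9 enol triflate); C3–C4 and C2–Cl of ring A; finally the isopropenyl–C5 and allyl–C10 bonds on a cyclohexenone.
- Enabling feature: in ring A the chlorine sits on C2, between the C1 and C3 methylenes and 1,3 to the gem-dimethyl carbon C4. This is the pattern left when a C4 tertiary cation is attacked by the terminal carbon of a C2=C3 vinyl group and C2 takes up chloride.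
- Forward order: ring B is bought as 2-methylcyclohexenone and receives the isopropenyl and allyl groups; ring A is closed by the chloride-terminated cyclisation; then come C11–C12, C17, the C7 acetate and the imide.
- Stereochemistry: C5 from ligand-controlled conjugate addition; C10 from allylation trans to the isopropenyl group; C2 from anti (equatorial) chloride capture in a chair; C9 from α-face hydroboration (also the thermodynamic epimer); C7 from axial hydride delivery to a 7-ketone; the E-alkene from a stabilised ylide.

Key step: step 2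

Remark: labdane numbering is used for all bicyclic compounds (ring A = C1–C5 and C10, ring B = C5–C10, C17 = exocyclic methylene carbon, α = face opposite the C10 methyl). The ligand antipode in step 1 is assumed to be the one that gives the 3S adduct.

**Route**

Step 1
Reactants: 1 2-methylcyclohex-2-en-1-one; 2 isopropenylmagnesium bromide; 3 allyl bromide
Product: 5 (2S,3S)-2-allyl-2-methyl-3-(prop-1-en-2-yl)cyclohexan-1-one, via bromomagnesium enolate 4 (not isolated)
Conditions: 2, CuBr·SMe2 (5 mol%), Josiphos-type ferrocenyl diphosphine (6 mol%), t-BuOMe, –78 °C; then 3, DMPU, –78 → 23 °C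
Reagents that add atoms: none
Why: Copper-catalysed asymmetric conjugate addition of a Grignard reagent to an α-substituted cyclohexenone should set C5 under ligand control and leave the regiodefined enolate 4, which is C-allylated on the face opposite the new isopropenyl group, so that the quaternary C10 forms with allyl trans to isopropenyl (tandem conjugate addition–enolate alkylation).

Step 2
Reactants: 5 (2S,3S)-2-allyl-2-methyl-3-(prop-1-en-2-yl)cyclohexan-1-one
Product: 7 (4aS,7S,8aS)-7-chloro-5,5,8a-trimethyloctahydronaphthalen-1(2H)-one, via tertiary chloride 6 (not isolated)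
Conditions: HCl (1.1 equiv), CH2Cl2, 0 °C; then SnCl4 (2.2 equiv), –78 → –30 °C
Reagents that add atoms: hydrogen chloride, Cl
Why: Markovnikov hydrochlorination touches only the 1,1-disubstituted alkene and gives tertiary chloride 6, which SnCl4 (also bound to the ketone) ionises to the C4 cation with SnCl5– as counter-ion. The terminal vinyl carbon C3 attacks C4 in a 6-endo-trig closure of ring A through a chair; because the C5–C4 and C10–C1 bonds are both equatorial on ring B, the decalin can only be trans-fused. Chloride is returned to the developing C2 cation anti to the new C3–C4 bond, that is equatorially, which sets C2 as 2α; this is also the thermodynamic epimer, since a 2β-chloride would be syn-axial to the C4 and C10 methyl groups. The closest known reaction type is the Lewis-acid-promoted, halide-terminated cation–olefin cyclisation, the carbocyclic counterpart of the halo-Prins reaction. The step needs ionisation at C4 only and endo rather than 5-exo attack: the first is secured because only the tertiary chloride ionises and the monosubstituted alkene is inert to HCl under these conditions, the second because endo attack leads to a secondary rather than a primary cation.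

Step 3
Reactants: 7 (4aS,7S,8aS)-7-chloro-5,5,8a-trimethyloctahydronaphthalen-1(2H)-one
Product: 9 2α-chloro-4,4,10-trimethyl-trans-decal-8-en-9-yl trifluoromethanesulfonate, via potassium enolate 8 (not isolated)
Conditions: KHMDS, THF, –78 °C; then PhNTf2, –78 → 0 °C
Reagents that add atoms: potassium bis(trimethylsilyl)amide (potassium in 8 only), C[Si](C)(C)[N-][Si](C)(C)C.[K+]; N-phenylbis(trifluoromethanesulfonimide), O=S(=O)(N(c1ccccc1)S(=O)(=O)C(F)(F)F)C(F)(F)F
Why: The ketone can enolise only towards C8 because C10 is quaternary, so deprotonation and O-sulfonylation give a single enol triflate (enol triflate formation), and the equatorial chloride, which has no antiperiplanar hydrogen, should survive the base.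

Step 4
Reactants: 9 2α-chloro-4,4,10-trimethyl-trans-decal-8-en-9-yl trifluoromethanesulfonate; 10 (1,3-dioxolan-2-ylmethyl)zinc bromide
Product: 11 2α-chloro-13,14,15,16,17-pentanorlabd-8-en-12-al ethylene acetal
Conditions: 10 (2 equiv), Pd(dppf)Cl2 (5 mol%), LiCl, THF/NMP, 50 °C
Reagents that add atoms: none
Why: Negishi sp2–sp3 cross-coupling of an enol triflate with a functionalised alkylzinc halide forms C9–C11 and brings in C12 at the aldehyde oxidation level as its dioxolane; the unactivated secondary chloride does not undergo oxidative addition.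

Step 5
Reactants: 11 2α-chloro-13,14,15,16,17-pentanorlabd-8-en-12-al ethylene acetal
Product: 13 2α-chloro-8α-hydroxy-13,14,15,16,17-pentanorlabdan-12-al ethylene acetal (9α-H), via alkylborane 12 (not isolated)
Conditions: BH3·THF, THF, 0 → 23 °C; then NaOH, H2O2, 0 °C
Reagents that add atoms: borane (boron in 12 only), B; hydrogen peroxide, OO
Why: Hydroboration–oxidation of the trisubstituted Δ8 alkene puts boron on the less substituted C8 and delivers H and B syn from the α face, away from the axial C10 methyl group, which sets C9 with 9α-H and an equatorial β side chain.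

Step 6
Reactants: 13 2α-chloro-8α-hydroxy-13,14,15,16,17-pentanorlabdan-12-al ethylene acetal
Product: 14 2α-chloro-8-oxo-13,14,15,16,17-pentanorlabdan-12-al ethylene acetal
Conditions: Dess–Martin periodinane, pyridine, CH2Cl2, 23 °C
Reagents that add atoms: none
Why: Buffered Dess–Martin oxidation of a secondary alcohol leaves the acetal intact, and the now epimerisable C9 already carries the thermodynamically preferred equatorial side chain.

Step 7
Reactants: 14 2α-chloro-8-oxo-13,14,15,16,17-pentanorlabdan-12-al ethylene acetal
Product: 15 2α-chloro-13,14,15,16-tetranorlabd-8(17)-en-12-al ethylene acetal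
Conditions: Ph3PCH3Br, KOt-Bu, toluene, 80 °C
Reagents that add atoms: methyltriphenylphosphonium bromide, C[P+](c1ccccc1)(c1ccccc1)c1ccccc1.[Br-]
Why: Wittig methylenation of an 8-oxolabdane-type ketone installs C17 as the exocyclic alkene, and any enolisation at C9 under the basic conditions returns the favoured equatorial epimer.

Step 8
Reactants: 15 2α-chloro-13,14,15,16-tetranorlabd-8(17)-en-12-al ethylene acetal
Product: 16 2α-chloro-7α-hydroxy-13,14,15,16-tetranorlabd-8(17)-en-12-al ethylene acetal
Conditions: SeO2 (0.3 equiv), t-BuOOH, CH2Cl2, 23 °C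
Reagents that add atoms: selenium dioxide (oxygen-transfer agent), O=[Se]=O; tert-butyl hydroperoxide (terminal oxidant), CC(C)(C)OO
Why: Selenium dioxide allylic oxidation (ene reaction then [2,3]-sigmatropic shift) of the 1,1-disubstituted alkene should oxidise the allylic methylene C7 rather than the hindered methine C9 and keep the double bond exocyclic, with oxygen expected on the axial α face.

Step 9
Reactants: 16 2α-chloro-7α-hydroxy-13,14,15,16-tetranorlabd-8(17)-en-12-al ethylene acetal
Product: 17 2α-chloro-7-oxo-13,14,15,16-tetranorlabd-8(17)-en-12-al ethylene acetal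
Conditions: Dess–Martin periodinane, pyridine, CH2Cl2, 0 → 23 °C
Reagents that add atoms: none
Why: Dess–Martin oxidation of the allylic alcohol under buffered, non-isomerising conditions gives the exocyclic enone and erases the C7 configuration so that it can be reset.

Step 10
Reactants: 17 2α-chloro-7-oxo-13,14,15,16-tetranorlabd-8(17)-en-12-al ethylene acetal
Product: 18 2α-chloro-7β-hydroxy-13,14,15,16-tetranorlabd-8(17)-en-12-al ethylene acetal
Conditions: NaBH4, CeCl3·7H2O, MeOH, –78 °C
Reagents that add atoms: none
Why: Luche reduction gives 1,2-reduction of the enone, and the small hydride should attack C7 axially from the α face, where it meets only 1,3-diaxial hydrogens, to give the equatorial 7β-alcohol.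

Step 11
Reactants: 18 2α-chloro-7β-hydroxy-13,14,15,16-tetranorlabd-8(17)-en-12-al ethylene acetal
Product: 19 7β-acetoxy-2α-chloro-13,14,15,16-tetranorlabd-8(17)-en-12-al ethylene acetal
Conditions: Ac2O, pyridine, DMAP (cat.), CH2Cl2, 23 °C
Reagents that add atoms: acetic anhydride, CC(=O)OC(C)=O
Why: DMAP-catalysed acetylation of an unhindered equatorial secondary alcohol proceeds with retention at C7.

Step 12
Reactants: 19 7β-acetoxy-2α-chloro-13,14,15,16-tetranorlabd-8(17)-en-12-al ethylene acetal
Product: 20 7β-acetoxy-2α-chloro-13,14,15,16-tetranorlabd-8(17)-en-12-al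
Conditions: 1 M aq. HCl, THF, 23 °C
Reagents that add atoms: water, O
Why: Acid-catalysed acetal hydrolysis releases the aldehyde, and dilute acid at room temperature should leave the allylic acetate and the exocyclic alkene untouched.

Step 13
Reactants: 21 maleimide
Product: 22 3-(triphenyl-λ5-phosphanylidene)pyrrolidine-2,5-dione
Conditions: PPh3, acetone, 56 °C
Reagents that add atoms: triphenylphosphine, c1ccc(cc1)P(c1ccccc1)c1ccccc1
Why: Conjugate addition of the phosphine to maleimide followed by proton transfer gives the stabilised succinimide ylide (phospha-Michael addition).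

Step 14
Reactants: 20 7β-acetoxy-2α-chloro-13,14,15,16-tetranorlabd-8(17)-en-12-al; 22 3-(triphenyl-λ5-phosphanylidene)pyrrolidine-2,5-dione
Product: 23 7β-acetoxy-2α-chlorolabda-8(17),12E-diene-15,16-dicarboximide (CNP0220384.1)
Conditions: MeOH, 65 °C
Reagents that add atoms: none
Why: Wittig olefination with a stabilised imide ylide forms C12=C13 with E geometry (chain anti to the C16 carbonyl) under neutral conditions that spare the acetate and the N–H imide.

**Compound list**

1 | 2-methylcyclohex-2-en-1-one | CC1=CCCCC1=O | starting material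
2 | isopropenylmagnesium bromide | CC(=C)[Mg]Br | starting material
3 | allyl bromide | C=CCBr | starting material
4 | bromomagnesium (S)-2-methyl-3-(prop-1-en-2-yl)cyclohex-1-en-1-olate | CC1=C(O[Mg]Br)CCC[C@H]1C(C)=C | intermediate
5 | (2S,3S)-2-allyl-2-methyl-3-(prop-1-en-2-yl)cyclohexan-1-one (allyl trans to isopropenyl) | O=C1CCC[C@@H](C(C)=C)[C@]1(C)CC=C | intermediate
6 | (2S,3R)-2-allyl-3-(2-chloropropan-2-yl)-2-methylcyclohexan-1-one | O=C1CCC[C@@H](C(C)(C)Cl)[C@]1(C)CC=C | intermediate
7 | (4aS,7S,8aS)-7-chloro-5,5,8a-trimethyloctahydronaphthalen-1(2H)-one (2α-chloro-4,4,10-trimethyl-trans-decal-9-one; 5α-H, 10β-CH3, equatorial Cl) | C1CC[C@H]2C(C)(C)C[C@H](Cl)C[C@]2(C)C1=O | intermediate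
8 | potassium enolate of 7 (C8=C9) | [K+].[O-]C1=CCC[C@H]2C(C)(C)C[C@H](Cl)C[C@]12C | intermediate
9 | 2α-chloro-4,4,10-trimethyl-trans-decal-8-en-9-yl trifluoromethanesulfonate | FC(F)(F)S(=O)(=O)OC1=CCC[C@H]2C(C)(C)C[C@H](Cl)C[C@]12C | intermediate
10 | (1,3-dioxolan-2-ylmethyl)zinc bromide | Br[Zn]CC1OCCO1 | starting material
11 | 2α-chloro-13,14,15,16,17-pentanorlabd-8-en-12-al ethylene acetal (C9 carries CH2–dioxolane; Δ8 alkene with C8–H) | C1COC(O1)CC2=CCC[C@H]3C(C)(C)C[C@H](Cl)C[C@]23C | intermediate
12 | 8α-boryl derivative of 11 (9α-H) | B[C@@H]1CC[C@H]2C(C)(C)C[C@H](Cl)C[C@]2(C)[C@H]1CC1OCCO1 | intermediate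
13 | 2α-chloro-8α-hydroxy-13,14,15,16,17-pentanorlabdan-12-al ethylene acetal (9α-H) | O[C@@H]1CC[C@H]2C(C)(C)C[C@H](Cl)C[C@]2(C)[C@H]1CC1OCCO1 | intermediate
14 | 2α-chloro-8-oxo-13,14,15,16,17-pentanorlabdan-12-al ethylene acetal (9α-H) | O=C1CC[C@H]2C(C)(C)C[C@H](Cl)C[C@]2(C)[C@H]1CC1OCCO1 | intermediate
15 | 2α-chloro-13,14,15,16-tetranorlabd-8(17)-en-12-al ethylene acetal | C=C1CC[C@H]2C(C)(C)C[C@H](Cl)C[C@]2(C)[C@H]1CC1OCCO1 | intermediate
16 | 2α-chloro-7α-hydroxy-13,14,15,16-tetranorlabd-8(17)-en-12-al ethylene acetal (axial OH) | C=C1[C@H](O)C[C@H]2C(C)(C)C[C@H](Cl)C[C@]2(C)[C@H]1CC1OCCO1 | intermediate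
17 | 2α-chloro-7-oxo-13,14,15,16-tetranorlabd-8(17)-en-12-al ethylene acetal | C=C1C(=O)C[C@H]2C(C)(C)C[C@H](Cl)C[C@]2(C)[C@H]1CC1OCCO1 | intermediate
18 | 2α-chloro-7β-hydroxy-13,14,15,16-tetranorlabd-8(17)-en-12-al ethylene acetal (equatorial OH) | C=C1[C@@H](O)C[C@H]2C(C)(C)C[C@H](Cl)C[C@]2(C)[C@H]1CC1OCCO1 | intermediate
19 | 7β-acetoxy-2α-chloro-13,14,15,16-tetranorlabd-8(17)-en-12-al ethylene acetal | C=C1[C@@H](OC(C)=O)C[C@H]2C(C)(C)C[C@H](Cl)C[C@]2(C)[C@H]1CC1OCCO1 | intermediate
20 | 7β-acetoxy-2α-chloro-13,14,15,16-tetranorlabd-8(17)-en-12-al | C=C1[C@@H](OC(C)=O)C[C@H]2C(C)(C)C[C@H](Cl)C[C@]2(C)[C@H]1CC=O | intermediate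
21 | maleimide | O=C1C=CC(=O)N1 | starting material
22 | 3-(triphenyl-λ5-phosphanylidene)pyrrolidine-2,5-dione | O=C1CC(=P(c2ccccc2)(c2ccccc2)c2ccccc2)C(=O)N1 | intermediate
23 | 7β-acetoxy-2α-chlorolabda-8(17),12E-diene-15,16-dicarboximide (CNP0220384.1) | C=C1[C@@H](OC(C)=O)C[C@H]2C(C)(C)C[C@H](Cl)C[C@]2(C)[C@H]1C/C=C1\CC(=O)NC1=O | target

**Step count**

Total: 14 steps. Longest linear sequence: 13 steps (steps 1–12 and 14); step 13 is a one-step side branch.

**Steps most likely to fail**

Step 2. The ion pair may lose the C5 proton, giving the tetrasubstituted alkene and scrambling C5, or may collapse back to the tertiary chloride faster than the weakly nucleophilic vinyl group attacks; chloride return to C2 may also be unselective. The fallback sets out from 5 and keeps the C3–C4 ring closure but lets solvent end the cyclisation. In formic acid at 23–40 °C the same cation should close ring A with capture of the C2 cation by formate to give 2α-formyloxy-4,4,10-trimethyl-trans-decal-9-one F1. Methanolysis (K2CO3, MeOH) gives 2α-hydroxy-4,4,10-trimethyl-trans-decal-9-one F2. Thionyl chloride converts this into the chlorosulfite F3, and catalytic TiCl4 collapses it with retention (front-side chloride delivery, known for cyclic secondary alcohols) to return to 7. An invertive chlorination is not used because it would give the axial 2β-chloride.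

Step 1. Facial selectivity in the copper-catalysed addition of an alkenyl Grignard reagent may be poor, and C-allylation of the magnesium enolate may be sluggish. The fallback sets out from 1 and replaces asymmetric catalysis by resolution. Addition of 2 with CuI and no chiral ligand, trapping with Me3SiCl, regeneration of the lithium enolate with MeLi and allylation with 3 should give 5 as a racemate with its enantiomer F4. NaBH4 reduction gives the alcohol F5 from 5 and the enantiomeric alcohol F6 from F4; the carbinol configuration is immaterial because it is oxidised again. Esterification with (S)-O-methylmandelic acid (DCC, DMAP) gives the ester F7 and the diastereomeric ester F8, which are separated by chromatography or crystallisation. Saponification of F7 (LiOH) returns the alcohol F5 as a single enantiomer, and Dess–Martin oxidation comes back to 5.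

Step 4. Transmetalation of the β-oxygenated alkylzinc reagent onto the hindered C9–palladium species may be slow, allowing reduction of the triflate or β-alkoxide loss from the zinc reagent. The fallback sets out from 9 and brings in C11–C12 as a vinyl group. Stille coupling with tributyl(vinyl)stannane (Pd(PPh3)4, LiCl, THF, 65 °C) gives the 9-vinyl diene F9. 9-BBN adds to the terminal vinyl carbon only, and oxidation (NaOH, H2O2) gives the homoallylic alcohol F10. Dess–Martin oxidation gives the aldehyde F11, which is acetalised at low temperature (1,2-bis(trimethylsilyloxy)ethane, TMSOTf, –78 °C) before the β,γ-alkene can move into conjugation; this rejoins the route at 11.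

Further compounds
F1 | step 2 | 2α-formyloxy-4,4,10-trimethyl-trans-decal-9-one | C1CC[C@H]2C(C)(C)C[C@H](OC=O)C[C@]2(C)C1=O
F2 | step 2 | 2α-hydroxy-4,4,10-trimethyl-trans-decal-9-one | C1CC[C@H]2C(C)(C)C[C@H](O)C[C@]2(C)C1=O
F3 | step 2 | chlorosulfite of F2 | C1CC[C@H]2C(C)(C)C[C@H](OS(=O)Cl)C[C@]2(C)C1=O
F4 | step 1 | (2R,3R)-2-allyl-2-methyl-3-(prop-1-en-2-yl)cyclohexan-1-one (enantiomer of 5) | O=C1CCC[C@H](C(C)=C)[C@@]1(C)CC=C
F5 | step 1 | (1S,2S,3S)-2-allyl-2-methyl-3-(prop-1-en-2-yl)cyclohexan-1-ol | O[C@H]1CCC[C@@H](C(C)=C)[C@]1(C)CC=C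
F6 | step 1 | (1R,2R,3R)-2-allyl-2-methyl-3-(prop-1-en-2-yl)cyclohexan-1-ol | O[C@@H]1CCC[C@H](C(C)=C)[C@@]1(C)CC=C
F7 | step 1 | (S)-O-methylmandelate of F5 | CO[C@H](C(=O)O[C@H]1CCC[C@@H](C(C)=C)[C@]1(C)CC=C)c1ccccc1
F8 | step 1 | (S)-O-methylmandelate of F6 | CO[C@H](C(=O)O[C@@H]1CCC[C@H](C(C)=C)[C@@]1(C)CC=C)c1ccccc1
F9 | step 4 | 2α-chloro-4,4,10-trimethyl-9-vinyl-trans-decal-8-ene | C=CC1=CCC[C@H]2C(C)(C)C[C@H](Cl)C[C@]12C
F10 | step 4 | 2α-chloro-13,14,15,16,17-pentanorlabd-8-en-12-ol | OCCC1=CCC[C@H]2C(C)(C)C[C@H](Cl)C[C@]12C
F11 | step 4 | 2α-chloro-13,14,15,16,17-pentanorlabd-8-en-12-al | O=CCC1=CCC[C@H]2C(C)(C)C[C@H](Cl)C[C@]12C
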